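**Plan**

1. Numbering: the chromanone is O1–C8a (ring A carbocycle, ring C heterocycle). Ring B is the benzene ring of the dihydrobenzofuran, whose furan atoms are written bf-O1, bf-C2 and bf-C3.
2. Feature: ring A (C4a, C5, C6, C7, C8, C8a) carries oxygen on C5, C7 and C8a (as O1) and the acyl carbon C4 on C4a. This is the alternating pattern of three head-to-tail acetates, so ring A unfolds at C4a–C5 into a CH2–CO–CH2–CO2Me chain on the enol-ether carbon of a 2-aryl-2,3-dihydropyran-4-one.
3. Cuts, in retrosynthetic order: three O–benzyl bonds; C4a–C5 (Claisen, ring A); O1–C8a (cyclodehydration, ring C); C4–C4a (dianion acylation); C2–C3 (crossed Claisen on the ring B ester); bf-O1–bf-C2 (benzylic etherification); bf-C2–bf-C3 (aldol).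
4. Forward: the dihydrobenzofuran is made first. The eight-carbon chain is then joined as acetate plus a dioxinone-masked triacetate, ring C closes under acid and ring A closes last. The whole chain is in place before ring C exists, so no strong base ever meets the 2-aryl-dihydropyranone.
5. Stereochemistry: bf-C3 comes from an Evans aldol with (R)-4-benzyl-2-oxazolidinone. bf-C2 comes from trans-selective ring closure directed by bf-C3. C2 comes from asymmetric transfer hydrogenation, and its C–O bond is never broken afterwards.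

Key step: step 16

Remark on the chemistry: the target is taken exactly as drawn, 2S in the chromanone and 2R,3S (trans) in the dihydrobenzofuran. O-Benzylvanillin, (R)-4-benzyl-2-oxazolidinone and 2,2,6-trimethyl-4H-1,3-dioxin-4-one are taken as purchasable.

**Step 1**
Reactants: 1 methyl 3,4-dihydroxybenzoate; 2 allyl bromide
Product: 3 methyl 4-(allyloxy)-3-hydroxybenzoate
Conditions: K2CO3 (1.0 equiv), DMF, 0 °C → rt
Reagents that add atoms: none
Why: Williamson ether synthesis in which the 4-OH, para to the ester, is the more acidic phenol, so one equivalent of carbonate ionises and alkylates it in preference to the 3-OH.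

**Step 2**
Reactants: 3 methyl 4-(allyloxy)-3-hydroxybenzoate
Product: 4 methyl 3-allyl-4,5-dihydroxybenzoate
Conditions: N,N-diethylaniline, 200 °C
Reagents that add atoms: none
Why: Aromatic Claisen rearrangement, whose [3,3] shift can rearomatise only at the free ortho carbon because the other ortho position carries the hydroxyl, so the allyl group ends next to the future bf-O1.

**Step 3**
Reactants: 4 methyl 3-allyl-4,5-dihydroxybenzoate
Product: 5 methyl 3-allyl-4,5-bis(methoxymethoxy)benzoate
Conditions: MOMCl, iPr2NEt, CH2Cl2, 0 °C → reflux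
Reagents that add atoms: chloromethyl methyl ether COCCl
Why: Routine acetal protection of both phenols, chosen because MOM ethers tolerate the oxidation, boron aldol and borohydride steps and leave under the same acid that later closes the dihydrobenzofuran.

**Step 4**
Reactants: 5 methyl 3-allyl-4,5-bis(methoxymethoxy)benzoate
Product: 7 2-[5-(methoxycarbonyl)-2,3-bis(methoxymethoxy)phenyl]acetic acid, via arylacetaldehyde 6 (not isolated)
Conditions: KMnO4 (cat.), NaIO4, t-BuOH/aq. phosphate buffer (pH 7.5), rt; citric acid to pH 4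
Reagents that add atoms: potassium permanganate [K+].[O-][Mn](=O)(=O)=O; sodium periodate [Na+].[O-]I(=O)(=O)=O; water O
Why: Lemieux–von Rudloff oxidation, in which catalytic permanganate dihydroxylates the terminal alkene, periodate cleaves the diol and the aldehyde is oxidised on to the acid in a near-neutral medium that MOM ethers and the methyl ester withstand.

**Step 5**
Reactants: 7 2-[5-(methoxycarbonyl)-2,3-bis(methoxymethoxy)phenyl]acetic acid; 8 (R)-4-benzyl-2-oxazolidinone
Product: 10 (4R)-4-benzyl-3-{2-[5-(methoxycarbonyl)-2,3-bis(methoxymethoxy)phenyl]acetyl}-1,3-oxazolidin-2-one, via pivalic mixed anhydride 9 (not isolated)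
Conditions: PivCl, Et3N, THF, −20 °C; then LiCl, 8, −20 °C → rt
Reagents that add atoms: none
Why: N-acylation of the oxazolidinone through a mixed anhydride with LiCl activation, a routine entry to Evans imides that spares the acidic arylacetyl unit any strong base.

**Step 6**
Reactants: 10 the N-arylacetyl imide; 11 4-(benzyloxy)-3-methoxybenzaldehyde
Product: 13 (4R)-4-benzyl-3-{(2R,3R)-3-[4-(benzyloxy)-3-methoxyphenyl]-3-hydroxy-2-[5-(methoxycarbonyl)-2,3-bis(methoxymethoxy)phenyl]propanoyl}-1,3-oxazolidin-2-one, via boron enolate 12 (not isolated)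
Conditions: Bu2BOTf, Et3N, CH2Cl2, −78 → 0 °C; 11, −78 → 0 °C; H2O2, MeOH, pH 7 buffer, 0 °C
Reagents that add atoms: none
Why: Evans syn-aldol reaction, in which the (Z)-boron enolate reacts through a Zimmerman–Traxler chair on the face away from the benzyl group of the (R)-auxiliary, fixing the aryl-bearing carbon (future bf-C3) as R in the imide, which becomes the required S once the imide carbonyl is reduced to CH2OH and the priorities change.

**Step 7**
Reactants: 13 the syn-aldol imide
Product: 14 methyl 3-{(1R,2S)-1-[4-(benzyloxy)-3-methoxyphenyl]-1,3-dihydroxypropan-2-yl}-4,5-bis(methoxymethoxy)benzoate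
Conditions: NaBH4, THF/H2O (4:1), 0 °C → rt
Reagents that add atoms: none
Why: Reductive removal of the auxiliary by aqueous borohydride, which attacks the activated exocyclic imide carbonyl but not the aromatic methyl ester, and which is done before the phenols are freed so that no benzofuranone can form at the acyl stage.

**Step 8**
Reactants: 14 the bis-MOM diol
Product: 16 methyl (2R,3S)-2-[4-(benzyloxy)-3-methoxyphenyl]-7-hydroxy-3-(hydroxymethyl)-2,3-dihydro-1-benzofuran-5-carboxylate, via free catechol diol 15 (not isolated)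
Conditions: HCl (1 M in MeOH), 40 °C
Reagents that add atoms: none
Why: Acid methanolysis frees the catechol and the p-benzyloxy-stabilised benzylic cation is captured by the adjacent phenol (acid-mediated phenylcoumaran closure), bf-C3 steering the aryl group to the opposite face so that the trans-(2R,3S) ring forms whatever the carbinol configuration was.

**Step 9**
Reactants: 16 the 7-hydroxy-3-hydroxymethyl dihydrobenzofuran ester
Product: 17 methyl (2R,3S)-7-(benzyloxy)-2-[4-(benzyloxy)-3-methoxyphenyl]-3-[(benzyloxy)methyl]-2,3-dihydro-1-benzofuran-5-carboxylate (Ar*–CO2Me, where Ar* is this tribenzylated dihydrobenzofuran-5-yl group)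
Conditions: NaH, BnBr, Bu4NI (cat.), DMF, 0 °C → rt
Reagents that add atoms: benzyl bromide BrCc1ccccc1
Why: Williamson benzylation of the phenol and the primary alcohol in one operation, giving ethers that survive every later base, acid and heat step and can be removed at the end under neutral conditions.

**Step 10**
Reactants: 17 Ar*–CO2Me; 18 methyl acetate
Product: 19 methyl 3-Ar*-3-oxopropanoate
Conditions: LiN(SiMe3)2, THF, −78 → 0 °C; aq. NH4Cl
Reagents that add atoms: none
Why: Crossed Claisen condensation, in which the benzoate cannot enolise, so the lithium enolate of methyl acetate is acylated by it and the product is shielded as its enolate until the quench.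

**Step 11**
Reactants: 19 methyl 3-Ar*-3-oxopropanoate
Product: 20 methyl (3S)-3-Ar*-3-hydroxypropanoate
Conditions: RuCl[(S,S)-TsDPEN](p-cymene) (cat.), HCO2H/Et3N (5:2), CH2Cl2, 30 °C
Reagents that add atoms: none
Why: Noyori–Ikariya asymmetric transfer hydrogenation of an aryl ketone, in which the (S,S)-catalyst delivers hydride to the face that gives the S carbinol (future C2) under catalyst control, the existing stereocentres being remote.

**Step 12**
Reactants: 20 methyl (3S)-3-Ar*-3-hydroxypropanoate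
Product: 21 (3S)-3-Ar*-3-hydroxy-N-methoxy-N-methylpropanamide
Conditions: MeNH(OMe)·HCl, iPrMgCl, THF, −20 → 0 °C
Reagents that add atoms: N,O-dimethylhydroxylamine hydrochloride CNOC.Cl
Why: Weinreb amide synthesis by aminolysis of the ester with the chloromagnesium amide, which works on unprotected β-hydroxy esters because the alkoxide formed first is inert.

**Step 13**
Reactants: 22 2,2,6-trimethyl-4H-1,3-dioxin-4-one; 23 acetyl chloride
Product: 24 2,2-dimethyl-6-(2-oxopropyl)-4H-1,3-dioxin-4-one
Conditions: LiN(SiMe3)2, THF, −78 °C; then 23, −78 °C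
Reagents that add atoms: none
Why: γ-Selective C-acylation of the lithium dienolate of the dioxinone (vinylogous Claisen-type acylation), which gives the masked triacetate unit that supplies C4a and C5–C8a.

**Step 14**
Reactants: 21 the β-hydroxy Weinreb amide; 24 the keto-dioxinone
Product: 26 (2S)-2-Ar*-6-[(2,2-dimethyl-4-oxo-4H-1,3-dioxin-6-yl)methyl]-2,3-dihydro-4H-pyran-4-one, via hydroxy diketo-dioxinone 25 (not isolated)
Conditions: 24 (excess), LiN(iPr)2, THF, −78 °C; 21, −78 → −20 °C; cold 1 M HCl; crude in CH2Cl2, TFA (cat.), 0 °C → rt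
Reagents that add atoms: none
Why: Claisen-type acylation of a 1,3-dicarbonyl dianion at its terminal carbon by a Weinreb amide whose lithium alkoxide cannot be eliminated, followed by acid-catalysed hemiketalisation and dehydration of the δ-hydroxy-1,3-diketone, a closure that leaves the C2–O bond and hence the S configuration untouched.

**Step 15**
Reactants: 26 the dihydropyranone–dioxinone
Product: 28 methyl 4-[(2S)-2-Ar*-4-oxo-3,4-dihydro-2H-pyran-6-yl]-3-oxobutanoate, via acylketene 27 (not isolated)
Conditions: MeOH (excess), toluene, 110 °C (sealed tube)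
Reagents that add atoms: methanol CO
Why: Thermal retro-[4+2] cleavage of the dioxinone releases acetone and an acylketene, which excess methanol traps as the β-keto ester under neutral conditions that cannot open ring C.

**Step 16**
Reactants: 28 methyl 4-[(2S)-2-Ar*-4-oxo-3,4-dihydro-2H-pyran-6-yl]-3-oxobutanoate
Product: 30 tri-O-benzyl silyhermin B, (2S)-2-Ar*-5,7-dihydroxychroman-4-one, via diketo tautomer 29 (not isolated)
Conditions: Mg(OMe)2 (3 equiv), MeOH/THF, 0 °C → rt; cold aq. AcOH
Reagents that add atoms: none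
Why: Proposed new method: Mg(OMe)2 deprotonates the methylene between pyranone C6 and the chain ketone, the charge of this extended enolate runs through C6=C5 to the C4 oxygen, and magnesium held by that oxygen and by the ester carbonyl guides C5 (future C4a) onto the ester carbon; methoxide leaves, C4a–C5 is formed, and diketo tautomer 29 enolises at once to the phloroglucinol, which is withdrawn from all equilibria as its magnesium 4-oxo-5-olate chelate. The closest known reaction type is the base- or Mg(OMe)2-promoted Claisen (Dieckmann-type) folding of 3,5,7-trioxo esters and of pyrone-masked polyketo esters to acylphloroglucinols; new here is that the nucleophile is the α-carbon of a cyclic vinylogous ester whose enol oxygen already is O1. Ring A closes in the 6-(enolexo)-exo-trig mode. No stereocentre is made, and C2 should be kept because the chain methylenes are more acidic than C3–H by many pKa units, so a methoxide-level base ionises only the chain and the anionic ring C then resists both C3 deprotonation (the entry to E1cB cleavage of O1–C2) and methoxide addition at C6. Site selectivity is built into the substrate: attack of the terminal methylene on C4 would need a bridged ring with a bridgehead alkene, O-acylation through the C4 oxygen would need an eight-membered enol lactone, and the chain ketone has no six-membered partner, so the Claisen fold is the only closure within reach. Low temperature, a short reaction time and the cold acetic acid quench limit the exposure of flavanone 30 to base.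

**Step 17**
Reactants: 30 tri-O-benzyl silyhermin B
Product: 31 silyhermin B
Conditions: H2 (1 atm), 10% Pd/C, EtOAc/MeOH, rt
Reagents that add atoms: none
Why: Catalytic hydrogenolysis of the three benzyl ethers under neutral conditions, chosen because neither acid nor base, either of which can open ring C and erode C2, is present.

**Compound list**

1 | methyl 3,4-dihydroxybenzoate | COC(=O)c1ccc(O)c(O)c1 | starting material
2 | allyl bromide | C=CCBr | starting material
3 | methyl 4-(allyloxy)-3-hydroxybenzoate | COC(=O)c1ccc(OCC=C)c(O)c1 | intermediate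
4 | methyl 3-allyl-4,5-dihydroxybenzoate | COC(=O)c1cc(CC=C)c(O)c(O)c1 | intermediate
5 | methyl 3-allyl-4,5-bis(methoxymethoxy)benzoate | COC(=O)c1cc(CC=C)c(OCOC)c(OCOC)c1 | intermediate
6 | methyl 3,4-bis(methoxymethoxy)-5-(2-oxoethyl)benzoate | COC(=O)c1cc(CC=O)c(OCOC)c(OCOC)c1 | intermediate
7 | 2-[5-(methoxycarbonyl)-2,3-bis(methoxymethoxy)phenyl]acetic acid | COC(=O)c1cc(CC(=O)O)c(OCOC)c(OCOC)c1 | intermediate
8 | (R)-4-benzyl-2-oxazolidinone | O=C1N[C@H](Cc2ccccc2)CO1 | starting material
9 | pivalic mixed anhydride of 7 | COC(=O)c1cc(CC(=O)OC(=O)C(C)(C)C)c(OCOC)c(OCOC)c1 | intermediate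
10 | (4R)-4-benzyl-3-{2-[5-(methoxycarbonyl)-2,3-bis(methoxymethoxy)phenyl]acetyl}-1,3-oxazolidin-2-one | COC(=O)c1cc(CC(=O)N2[C@H](Cc3ccccc3)COC2=O)c(OCOC)c(OCOC)c1 | intermediate
11 | 4-(benzyloxy)-3-methoxybenzaldehyde | COc1cc(C=O)ccc1OCc2ccccc2 | starting material
12 | (Z)-dibutylboron enolate of 10 | CCCCB(CCCC)O/C(=C\c1cc(C(=O)OC)cc(OCOC)c1OCOC)N2[C@H](Cc3ccccc3)COC2=O | intermediate
13 | (2R,3R)-syn-aldol imide | COc1cc([C@H](O)[C@H](C(=O)N2[C@H](Cc3ccccc3)COC2=O)c4cc(C(=O)OC)cc(OCOC)c4OCOC)ccc1OCc5ccccc5 | intermediate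
14 | methyl 3-{(1R,2S)-1-[4-(benzyloxy)-3-methoxyphenyl]-1,3-dihydroxypropan-2-yl}-4,5-bis(methoxymethoxy)benzoate | COc1cc([C@H](O)[C@H](CO)c2cc(C(=O)OC)cc(OCOC)c2OCOC)ccc1OCc3ccccc3 | intermediate
15 | methyl 3-{(1R,2S)-1-[4-(benzyloxy)-3-methoxyphenyl]-1,3-dihydroxypropan-2-yl}-4,5-dihydroxybenzoate | COc1cc([C@H](O)[C@H](CO)c2cc(C(=O)OC)cc(O)c2O)ccc1OCc3ccccc3 | intermediate
16 | methyl (2R,3S)-2-[4-(benzyloxy)-3-methoxyphenyl]-7-hydroxy-3-(hydroxymethyl)-2,3-dihydro-1-benzofuran-5-carboxylate | COc1cc([C@@H]2Oc3c(O)cc(C(=O)OC)cc3[C@H]2CO)ccc1OCc4ccccc4 | intermediate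
17 | methyl (2R,3S)-7-(benzyloxy)-2-[4-(benzyloxy)-3-methoxyphenyl]-3-[(benzyloxy)methyl]-2,3-dihydro-1-benzofuran-5-carboxylate (Ar*–CO2Me) | COc1cc([C@@H]2Oc3c(OCc4ccccc4)cc(C(=O)OC)cc3[C@H]2COCc4ccccc4)ccc1OCc4ccccc4 | intermediate
18 | methyl acetate | COC(C)=O | starting material
19 | methyl 3-Ar*-3-oxopropanoate | COc1cc([C@@H]2Oc3c(OCc4ccccc4)cc(C(=O)CC(=O)OC)cc3[C@H]2COCc4ccccc4)ccc1OCc4ccccc4 | intermediate
20 | methyl (3S)-3-Ar*-3-hydroxypropanoate | COc1cc([C@@H]2Oc3c(OCc4ccccc4)cc([C@@H](O)CC(=O)OC)cc3[C@H]2COCc4ccccc4)ccc1OCc4ccccc4 | intermediate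
21 | (3S)-3-Ar*-3-hydroxy-N-methoxy-N-methylpropanamide | COc1cc([C@@H]2Oc3c(OCc4ccccc4)cc([C@@H](O)CC(=O)N(C)OC)cc3[C@H]2COCc4ccccc4)ccc1OCc4ccccc4 | intermediate
22 | 2,2,6-trimethyl-4H-1,3-dioxin-4-one | CC1=CC(=O)OC(C)(C)O1 | starting material
23 | acetyl chloride | CC(=O)Cl | starting material
24 | 2,2-dimethyl-6-(2-oxopropyl)-4H-1,3-dioxin-4-one | CC(=O)CC1=CC(=O)OC(C)(C)O1 | intermediate
25 | 6-[(6S)-6-Ar*-6-hydroxy-2,4-dioxohexyl]-2,2-dimethyl-4H-1,3-dioxin-4-one | COc1cc([C@@H]2Oc3c(OCc4ccccc4)cc([C@@H](O)CC(=O)CC(=O)CC5=CC(=O)OC(C)(C)O5)cc3[C@H]2COCc4ccccc4)ccc1OCc4ccccc4 | intermediate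
26 | (2S)-2-Ar*-6-[(2,2-dimethyl-4-oxo-4H-1,3-dioxin-6-yl)methyl]-2,3-dihydro-4H-pyran-4-one | COc1cc([C@@H]2Oc3c(OCc4ccccc4)cc([C@@H]5CC(=O)C=C(CC6=CC(=O)OC(C)(C)O6)O5)cc3[C@H]2COCc4ccccc4)ccc1OCc4ccccc4 | intermediate
27 | 4-[(2S)-2-Ar*-4-oxo-3,4-dihydro-2H-pyran-6-yl]-3-oxobut-1-en-1-one (acylketene) | COc1cc([C@@H]2Oc3c(OCc4ccccc4)cc([C@@H]5CC(=O)C=C(CC(=O)C=C=O)O5)cc3[C@H]2COCc4ccccc4)ccc1OCc4ccccc4 | intermediate
28 | methyl 4-[(2S)-2-Ar*-4-oxo-3,4-dihydro-2H-pyran-6-yl]-3-oxobutanoate | COc1cc([C@@H]2Oc3c(OCc4ccccc4)cc([C@@H]5CC(=O)C=C(CC(=O)CC(=O)OC)O5)cc3[C@H]2COCc4ccccc4)ccc1OCc4ccccc4 | intermediate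
29 | (2S)-2-Ar*-2,3-dihydro-4H-chromene-4,5,7(6H,8H)-trione (diketo tautomer of 30) | COc1cc([C@@H]2Oc3c(OCc4ccccc4)cc([C@@H]5CC(=O)C6=C(CC(=O)CC6=O)O5)cc3[C@H]2COCc4ccccc4)ccc1OCc4ccccc4 | intermediate
30 | tri-O-benzyl silyhermin B, (2S)-2-Ar*-5,7-dihydroxychroman-4-one | COc1cc([C@@H]2Oc3c(OCc4ccccc4)cc([C@@H]5CC(=O)c6c(O)cc(O)cc6O5)cc3[C@H]2COCc4ccccc4)ccc1OCc4ccccc4 | intermediate
31 | silyhermin B, (2S)-5,7-dihydroxy-2-[(2R,3S)-7-hydroxy-2-(4-hydroxy-3-methoxyphenyl)-3-(hydroxymethyl)-2,3-dihydro-1-benzofuran-5-yl]chroman-4-one | COc1cc([C@@H]2Oc3c(O)cc([C@@H]4CC(=O)c5c(O)cc(O)cc5O4)cc3[C@H]2CO)ccc1O | target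

**Step count**

Total step count: 17. Longest linear sequence: 16 (steps 1–12 and 14–17, from methyl 3,4-dihydroxybenzoate). Step 13 lies off the main line.

**Steps most likely to fail**

**Step 16.** Ring C may open before ring A closes. This could happen by E1cB cleavage of O1–C2 after stray deprotonation at C3, or by methoxide exchange at the enol-ether carbon. C2 would then be scrambled, or the freed chain would fold in the aldol sense. Alternatively, the doubly deprotonated β-keto ester may be too poor an electrophile, and the substrate may simply rest as its magnesium chelate.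

The fallback uses known chemistry, sets out from 17 and returns at 31. Ring A is brought in ready-made and ring C is closed by a catalytic asymmetric oxa-Michael addition.
- LiAlH4 (THF, 0 °C) reduces 17 to the benzylic alcohol F1, and MnO2 (CH2Cl2) oxidises it to the aldehyde F2.
- Purchasable 1-[2,4-bis(benzyloxy)-6-hydroxyphenyl]ethanone is C-acylated (LiN(SiMe3)2, di-tert-butyl dicarbonate) to the tert-butyl β-keto ester F3.
- Knoevenagel condensation of F2 with F3 (piperidine, AcOH, toluene, 4 Å sieves) gives the alkylidene β-keto ester F4.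
- The N-[3,5-bis(trifluoromethyl)phenyl]-N'-(9-deoxy-epi-cinchonan-9-yl)thiourea of the quinine/quinidine pair that leads to the 2S series (toluene, −25 °C) closes O1–C2 to the 3-(tert-butoxycarbonyl)flavanone F5.
- TsOH (toluene, 80 °C) removes the ester by cleavage and decarboxylation to give penta-O-benzyl silyhermin B F6.
- The hydrogenolysis conditions of step 17 convert F6 into 31.

**Step 14.** Three processes threaten this step. The lithium alkoxide may fragment by retro-aldol reaction on warming. Proton transfer between dianion and amide may stop the acylation. The diketo-dioxinone may aromatise by base-induced aldol condensation before the acid closure.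

The fallback sets out from 21 and returns at 26, replacing the acylation by aldol addition and oxidation.
- TESCl and imidazole give the silyl ether F7, and iBu2AlH (THF, −78 °C) gives the β-silyloxy aldehyde F8.
- The dianion of 24 adds to F8 at −78 °C without any warming to give the aldol F9. The new carbinol epimers are of no consequence.
- Dess–Martin periodinane oxidises F9 to the silyl-protected diketo-dioxinone F10.
- Aqueous TFA in CH2Cl2 removes the silyl group and closes ring C to 26.

**Step 7.** Hydride may attack the ring carbonyl of the hindered imide and open the auxiliary. The basic aqueous medium may also trigger retro-aldol cleavage of the electron-rich aldol.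

The fallback sets out from 13 and returns at 14. It separates auxiliary removal from reduction.
- LiOH/H2O2 (THF/H2O, 0 °C), which attacks the exocyclic carbonyl selectively, gives the β-hydroxy acid F11.
- BH3·THF (0 °C) reduces the carboxylic acid in the presence of the methyl benzoate to 14.

**Further compounds**

F1 | step 16 | Ar*–CH2OH, [(2R,3S)-7-(benzyloxy)-2-[4-(benzyloxy)-3-methoxyphenyl]-3-[(benzyloxy)methyl]-2,3-dihydro-1-benzofuran-5-yl]methanol | COc1cc([C@@H]2Oc3c(OCc4ccccc4)cc(CO)cc3[C@H]2COCc4ccccc4)ccc1OCc4ccccc4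
F2 | step 16 | Ar*–CHO, the corresponding 5-carbaldehyde | COc1cc([C@@H]2Oc3c(OCc4ccccc4)cc(C=O)cc3[C@H]2COCc4ccccc4)ccc1OCc4ccccc4
F3 | step 16 | tert-butyl 3-[2,4-bis(benzyloxy)-6-hydroxyphenyl]-3-oxopropanoate | CC(C)(C)OC(=O)CC(=O)c1c(O)cc(OCc2ccccc2)cc1OCc2ccccc2
F4 | step 16 | tert-butyl 3-Ar*-2-[2,4-bis(benzyloxy)-6-hydroxybenzoyl]prop-2-enoate (alkene geometry not fixed) | COc1cc([C@@H]2Oc3c(OCc4ccccc4)cc(C=C(C(=O)OC(C)(C)C)C(=O)c5c(O)cc(OCc6ccccc6)cc5OCc6ccccc6)cc3[C@H]2COCc4ccccc4)ccc1OCc4ccccc4
F5 | step 16 | tert-butyl (2S)-2-Ar*-5,7-bis(benzyloxy)-4-oxochroman-3-carboxylate (C3 labile) | COc1cc([C@@H]2Oc3c(OCc4ccccc4)cc([C@@H]5C(C(=O)OC(C)(C)C)C(=O)c6c(OCc7ccccc7)cc(OCc7ccccc7)cc6O5)cc3[C@H]2COCc4ccccc4)ccc1OCc4ccccc4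
F6 | step 16 | penta-O-benzyl silyhermin B, (2S)-2-Ar*-5,7-bis(benzyloxy)chroman-4-one | COc1cc([C@@H]2Oc3c(OCc4ccccc4)cc([C@@H]5CC(=O)c6c(OCc7ccccc7)cc(OCc7ccccc7)cc6O5)cc3[C@H]2COCc4ccccc4)ccc1OCc4ccccc4
F7 | step 14 | (3S)-3-Ar*-N-methoxy-N-methyl-3-(triethylsilyloxy)propanamide | COc1cc([C@@H]2Oc3c(OCc4ccccc4)cc([C@@H](O[Si](CC)(CC)CC)CC(=O)N(C)OC)cc3[C@H]2COCc4ccccc4)ccc1OCc4ccccc4
F8 | step 14 | (3S)-3-Ar*-3-(triethylsilyloxy)propanal | COc1cc([C@@H]2Oc3c(OCc4ccccc4)cc([C@@H](O[Si](CC)(CC)CC)CC=O)cc3[C@H]2COCc4ccccc4)ccc1OCc4ccccc4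
F9 | step 14 | 6-[(6S)-6-Ar*-4-hydroxy-2-oxo-6-(triethylsilyloxy)hexyl]-2,2-dimethyl-4H-1,3-dioxin-4-one (C4 epimers) | COc1cc([C@@H]2Oc3c(OCc4ccccc4)cc([C@@H](O[Si](CC)(CC)CC)CC(O)CC(=O)CC5=CC(=O)OC(C)(C)O5)cc3[C@H]2COCc4ccccc4)ccc1OCc4ccccc4
F10 | step 14 | 6-[(6S)-6-Ar*-2,4-dioxo-6-(triethylsilyloxy)hexyl]-2,2-dimethyl-4H-1,3-dioxin-4-one | COc1cc([C@@H]2Oc3c(OCc4ccccc4)cc([C@@H](O[Si](CC)(CC)CC)CC(=O)CC(=O)CC5=CC(=O)OC(C)(C)O5)cc3[C@H]2COCc4ccccc4)ccc1OCc4ccccc4
F11 | step 7 | (2R,3R)-3-[4-(benzyloxy)-3-methoxyphenyl]-3-hydroxy-2-[5-(methoxycarbonyl)-2,3-bis(methoxymethoxy)phenyl]propanoic acid | COc1cc([C@H](O)[C@H](C(=O)O)c2cc(C(=O)OC)cc(OCOC)c2OCOC)ccc1OCc3ccccc3
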